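The lactone ring (O6–C7–C1–C8–C9–C5) hides a cyclopentanone: the ketal carbon C5 and the lactone carbonyl C7 are linked only through O6, the Baeyer–Villiger image of an α-methoxy ketone, so C5 and C7 can arrive together as the two carbons of oxalate. The key step condenses an enantioenriched dimethyl 2-methyl-3-arylglutarate (C9–C8–C1, both termini ester-activated) with dimethyl oxalate; this double Claisen closure forms the C7–C1 and C5–C9 bonds and a cyclopentane-1,2-dione in one operation. The rhodium-set C8 centre then controls C9, C1 and C5, the enone bridge is annulated through a tethered Mukaiyama closure, and O6 is inserted last with retention.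

Key step: step 3

Numbering used below (target as 6-oxabicyclo[3.2.2]non-3-ene-2,7-dione): C1 bridgehead CH, C2 ketone, C3 (allyl-bearing), C4 (=CH), C5 ketal bridgehead (OMe), O6, C7 lactone C=O, C8 (CH–aryl), C9 (CH–CH3). Ar = 3,4,5-trimethoxyphenyl.

Assumption: (S)-BINAP is taken to deliver the aryl group to the enoate face that gives (3S)-4, by analogy with simple (E)-enoates; if the sense proves opposite, (R)-BINAP is used.

Step 1
Reactants: 1 dimethyl (E)-pent-2-enedioate (dimethyl glutaconate)
Product: 2 dimethyl (E)-4-methylpent-2-enedioate (racemic)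
Conditions: NaH (1.0 equiv), THF, 0 °C; MeI (1.0 equiv), 0 °C to rt
Reagents that add atoms: iodomethane, CI
Why: Enolate alkylation of the delocalised glutaconate anion at an ester α-carbon should give the mono-methyl diester; the new centre is racemic and is erased later, when it becomes the sp2 carbon of the diosphenol.

Step 2
Reactants: 2 dimethyl (E)-4-methylpent-2-enedioate; 3 (3,4,5-trimethoxyphenyl)boronic acid
Product: 4 dimethyl (3S)-2-methyl-3-(3,4,5-trimethoxyphenyl)pentanedioate (both C2 epimers)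
Conditions: [Rh(OH)((S)-BINAP)]2 (3 mol % Rh), dioxane/H2O (10:1), 50 °C
Reagents that add atoms: none
Why: Hayashi–Miyaura asymmetric conjugate addition: the aryl–rhodium species adds to the β-carbon of the enoate and the chiral diphosphine selects the enantioface, setting the aryl-bearing centre (C8 of the target), the only stereocentre made by catalysis; the neighbouring methyl-bearing centre forms as both epimers and is erased in step 4.

Step 3
Reactants: 4 dimethyl (3S)-2-methyl-3-(3,4,5-trimethoxyphenyl)pentanedioate; 5 dimethyl oxalate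
Product: 7 dimethyl (2R)-1-methyl-4,5-dioxo-2-(3,4,5-trimethoxyphenyl)cyclopentane-1,3-dicarboxylate (C1/C3 epimers; enolised), via acyclic α-oxalyl diester enolate 6 (not isolated)
Conditions: NaH (2.5 equiv), MeOH (cat.), THF, 0 °C to reflux; aq. HCl
Reagents that add atoms: none
Why: Mechanism: the CH2 α-carbon of 4 is acylated by one ester group of 5 (Claisen) to give the stabilised enolate 6, then the excess base deprotonates the methine α-carbon, which attacks the remaining oxalyl ester carbonyl and expels methoxide (Dieckmann-type), so the bonds that become C7–C1 and C5–C9 form in one operation. The closest known reaction type is the condensation of glutaric esters with oxalic esters to 3,5-bis(alkoxycarbonyl)cyclopentane-1,2-diones. The five-membered carbocycle closes by a 5-exo-trig acyl substitution. The C8 centre is not acidic and is carried through unchanged; the two new ester-bearing centres need no control, because one is an enolised β-dicarbonyl carbon and the other becomes sp2 in step 4. The step needs acylation at CH2 before the hindered methine and C- rather than O-acylation: the first is secured by sterics and acidity, the second by the reversibility of O-acylation and by withdrawal of the product as its doubly stabilised enolate, which also drives formation of the quaternary centre.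

Step 4
Reactants: 7 dimethyl (2R)-1-methyl-4,5-dioxo-2-(3,4,5-trimethoxyphenyl)cyclopentane-1,3-dicarboxylate
Product: 8 (4R)-2-hydroxy-3-methyl-4-(3,4,5-trimethoxyphenyl)cyclopent-2-en-1-one
Conditions: LiCl (4 equiv), DMSO/H2O, 120 °C
Reagents that add atoms: none
Why: Krapcho dealkoxycarbonylation should remove both β-keto ester groups, and the 1,2-dione then enolises toward the methyl-bearing carbon (diosphenol); the near-neutral medium is chosen to spare the γ-benzylic C8 centre.

Step 5
Reactants: 8 (4R)-2-hydroxy-3-methyl-4-(3,4,5-trimethoxyphenyl)cyclopent-2-en-1-one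
Product: 9 (4R)-2-methoxy-3-methyl-4-(3,4,5-trimethoxyphenyl)cyclopent-2-en-1-one
Conditions: MeI, K2CO3, acetone, 50 °C
Reagents that add atoms: iodomethane, CI
Why: O-Alkylation of the acidic diosphenol hydroxyl (Williamson-type) should install the methoxy group that ends on C5 of the target; no stereocentre is touched.

Step 6
Reactants: 10 methyl 3,3-dimethoxypropanoate
Product: 11 methyl 2-(dimethoxymethyl)pent-4-enoate (racemic)
Conditions: LiN(iPr)2, THF, −78 °C; allyl bromide, DMPU, −78 to −30 °C
Reagents that add atoms: allyl bromide, C=CCBr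
Why: Ester enolate alkylation at low temperature (to suppress β-elimination of methoxide) should give the α-allyl ester; the racemic centre becomes sp2 (C3) in step 10.

Step 7
Reactants: 11 methyl 2-(dimethoxymethyl)pent-4-enoate
Product: 12 2-(dimethoxymethyl)pent-4-enal (racemic)
Conditions: iBu2AlH (1.05 equiv), CH2Cl2, −78 °C
Reagents that add atoms: none
Why: Partial reduction of the ester through the stable tetrahedral aluminium hemiacetal (iBu2AlH reduction at −78 °C) should stop at the aldehyde, the future C2 carbon.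

Step 8
Reactants: 9 (4R)-2-methoxy-3-methyl-4-(3,4,5-trimethoxyphenyl)cyclopent-2-en-1-one; 12 2-(dimethoxymethyl)pent-4-enal
Product: 13 (4R,5R)-5-[2-(dimethoxymethyl)-1-hydroxypent-4-en-1-yl]-2-methoxy-3-methyl-4-(3,4,5-trimethoxyphenyl)cyclopent-2-en-1-one (side-chain diastereomers)
Conditions: LiN(iPr)2 (1.1 equiv), THF, −78 °C; then 12, −78 °C; NH4Cl
Reagents that add atoms: none
Why: Kinetic deprotonation of the enone at the α′ ring CH2 and lithium aldol addition; the aldehyde should approach the enolate anti to the adjacent aryl group, setting C1 trans to C8, while the two side-chain centres form as mixtures and are erased in step 10.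

Step 9
Reactants: 13 (4R,5R)-5-[2-(dimethoxymethyl)-1-hydroxypent-4-en-1-yl]-2-methoxy-3-methyl-4-(3,4,5-trimethoxyphenyl)cyclopent-2-en-1-one
Product: 15 (1R,5R,6R,7R)-2-hydroxy-4,5-dimethoxy-6-methyl-3-(prop-2-en-1-yl)-7-(3,4,5-trimethoxyphenyl)bicyclo[3.2.1]octan-8-one (C2/C3/C4 diastereomers), via bis-silylated enol ether 14 (not isolated)
Conditions: Li (3.5 equiv), NH3(l)/THF, tBuOH (1.0 equiv), −78 °C; isoprene; Me3SiCl, Et3N, −78 °C to rt; then Me3SiOTf (0.2 equiv), CH2Cl2, −78 to −20 °C; K2CO3 (cat.), MeOH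
Reagents that add atoms: none
Why: Dissolving-metal (Birch-type) enone reduction should protonate the β-carbon under thermodynamic control (methyl trans to aryl, C9) and give the enolate regiospecifically; after silylation the α-methoxy enol carbon of 14 attacks the oxocarbenium ion released from the acetal (intramolecular Mukaiyama aldol-type addition), and the tether on C1, which lies trans to the aryl group, forces closure on the methyl face so that the new quaternary C5 carries its methoxy group exo.

Step 10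
Reactants: 15 (1R,5R,6R,7R)-2-hydroxy-4,5-dimethoxy-6-methyl-3-(prop-2-en-1-yl)-7-(3,4,5-trimethoxyphenyl)bicyclo[3.2.1]octan-8-one
Product: 17 (1R,5R,6R,7R)-5-methoxy-6-methyl-3-(prop-2-en-1-yl)-7-(3,4,5-trimethoxyphenyl)bicyclo[3.2.1]oct-3-ene-2,8-dione, via saturated β-methoxy diketone 16 (not isolated)
Conditions: Dess–Martin periodinane, CH2Cl2, rt; then DBU, 0 °C to rt
Reagents that add atoms: none
Why: Dess–Martin oxidation of the secondary alcohol gives β-methoxy ketone 16, which should lose methanol by E1cB elimination to the conjugated enone (the bridgehead α-position cannot enolise, so only C3–H is removed); the four ring stereocentres are untouched and the three undefined centres disappear.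

Step 11
Reactants: 17 (1R,5R,6R,7R)-5-methoxy-6-methyl-3-(prop-2-en-1-yl)-7-(3,4,5-trimethoxyphenyl)bicyclo[3.2.1]oct-3-ene-2,8-dione
Product: 18 (1R,5S,8R,9R)-5-methoxy-9-methyl-3-(prop-2-en-1-yl)-8-(3,4,5-trimethoxyphenyl)-6-oxabicyclo[3.2.2]non-3-ene-2,7-dione (CNP0298078.1)
Conditions: mCPBA (1.2 equiv), CH2Cl2, 0 °C
Reagents that add atoms: mCPBA (3-chloroperoxybenzoic acid), O=C(OO)c1cccc(Cl)c1
Why: Baeyer–Villiger oxidation of the strained bridging ketone: the α-methoxy bridgehead carbon migrates in preference to the carbon flanked by two carbonyls and does so with retention, so O6 is inserted between C5 and C7 with the C5 geometry unchanged (the descriptor changes from R to S only through priorities); the conjugated ketone and enone alkene are unreactive and the monosubstituted alkene should be epoxidised more slowly.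

Compound list
1 | dimethyl (E)-pent-2-enedioate (dimethyl glutaconate) | COC(=O)/C=C/CC(=O)OC | starting material
2 | dimethyl (E)-4-methylpent-2-enedioate (racemic) | COC(=O)/C=C/C(C)C(=O)OC | intermediate
3 | (3,4,5-trimethoxyphenyl)boronic acid | COc1cc(B(O)O)cc(OC)c1OC | starting material
4 | dimethyl (3S)-2-methyl-3-(3,4,5-trimethoxyphenyl)pentanedioate (C2 epimers) | COC(=O)C[C@H](c1cc(OC)c(OC)c(OC)c1)C(C)C(=O)OC | intermediate
5 | dimethyl oxalate | COC(=O)C(=O)OC | starting material
6 | dimethyl (3R)-2-(2-methoxy-2-oxoacetyl)-4-methyl-3-(3,4,5-trimethoxyphenyl)pentanedioate, as sodium enolate (not isolated) | COC(=O)C(=O)C(C(=O)OC)[C@H](c1cc(OC)c(OC)c(OC)c1)C(C)C(=O)OC | intermediate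
7 | dimethyl (2R)-1-methyl-4,5-dioxo-2-(3,4,5-trimethoxyphenyl)cyclopentane-1,3-dicarboxylate (C1/C3 epimers; enolised) | O=C1C(=O)C(C)(C(=O)OC)[C@@H](c2cc(OC)c(OC)c(OC)c2)C1C(=O)OC | intermediate
8 | (4R)-2-hydroxy-3-methyl-4-(3,4,5-trimethoxyphenyl)cyclopent-2-en-1-one | O=C1C(O)=C(C)[C@@H](c2cc(OC)c(OC)c(OC)c2)C1 | intermediate
9 | (4R)-2-methoxy-3-methyl-4-(3,4,5-trimethoxyphenyl)cyclopent-2-en-1-one | O=C1C(OC)=C(C)[C@@H](c2cc(OC)c(OC)c(OC)c2)C1 | intermediate
10 | methyl 3,3-dimethoxypropanoate | COC(OC)CC(=O)OC | starting material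
11 | methyl 2-(dimethoxymethyl)pent-4-enoate (racemic) | COC(OC)C(CC=C)C(=O)OC | intermediate
12 | 2-(dimethoxymethyl)pent-4-enal (racemic) | COC(OC)C(CC=C)C=O | intermediate
13 | (4R,5R)-5-[2-(dimethoxymethyl)-1-hydroxypent-4-en-1-yl]-2-methoxy-3-methyl-4-(3,4,5-trimethoxyphenyl)cyclopent-2-en-1-one (side-chain diastereomers) | O=C1C(OC)=C(C)[C@@H](c2cc(OC)c(OC)c(OC)c2)[C@@H]1C(O)C(CC=C)C(OC)OC | intermediate
14 | {[(3R,4R,5R)-5-[2-(dimethoxymethyl)-1-(trimethylsilyloxy)pent-4-en-1-yl]-2-methoxy-3-methyl-4-(3,4,5-trimethoxyphenyl)cyclopent-1-en-1-yl]oxy}trimethylsilane (not isolated) | C[Si](C)(C)OC1=C(OC)[C@H](C)[C@@H](c2cc(OC)c(OC)c(OC)c2)[C@@H]1C(O[Si](C)(C)C)C(CC=C)C(OC)OC | intermediate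
15 | (1R,5R,6R,7R)-2-hydroxy-4,5-dimethoxy-6-methyl-3-(prop-2-en-1-yl)-7-(3,4,5-trimethoxyphenyl)bicyclo[3.2.1]octan-8-one (C2/C3/C4 diastereomers) | C=CCC1C(OC)[C@@]2(OC)C(=O)[C@@H](C1O)[C@H](c1cc(OC)c(OC)c(OC)c1)[C@H]2C | intermediate
16 | (1R,5R,6R,7R)-4,5-dimethoxy-6-methyl-3-(prop-2-en-1-yl)-7-(3,4,5-trimethoxyphenyl)bicyclo[3.2.1]octane-2,8-dione (not isolated) | C=CCC1C(OC)[C@@]2(OC)C(=O)[C@@H](C1=O)[C@H](c1cc(OC)c(OC)c(OC)c1)[C@H]2C | intermediate
17 | (1R,5R,6R,7R)-5-methoxy-6-methyl-3-(prop-2-en-1-yl)-7-(3,4,5-trimethoxyphenyl)bicyclo[3.2.1]oct-3-ene-2,8-dione | C=CCC1=C[C@@]2(OC)C(=O)[C@@H](C1=O)[C@H](c1cc(OC)c(OC)c(OC)c1)[C@H]2C | intermediate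
18 | (1R,5S,8R,9R)-5-methoxy-9-methyl-3-(prop-2-en-1-yl)-8-(3,4,5-trimethoxyphenyl)-6-oxabicyclo[3.2.2]non-3-ene-2,7-dione | C=CCC1=C[C@@]2(OC)OC(=O)[C@@H](C1=O)[C@H](c1cc(OC)c(OC)c(OC)c1)[C@H]2C | target

Total step count: 11. Longest linear sequence: 9 steps (steps 1–5 and 8–11; steps 6–7 make the side-chain aldehyde).

Steps most likely to fail

1. Step 9. The dissolving-metal stage may over-reduce (loss of the central methoxy group of the arene or of the α-methoxy group), protonation at C9 may not be fully trans-selective, and the acetal may lose methanol to an enol ether instead of closing the C5–C4 bond. Fallback, setting out from 9 and coming back at 17: 9 is reduced on its own (Li, NH3, tBuOH; NH4Cl) to (2RS,3R,4S)-2-methoxy-3-methyl-4-(3,4,5-trimethoxyphenyl)cyclopentan-1-one F1. Separately, prop-2-yn-1-ol is carbometallated with allylmagnesium bromide and the alkenylmagnesium species is quenched with iodine to give (Z)-2-(iodomethylidene)pent-4-en-1-ol F2. MnO2 then oxidises F2 to (Z)-2-(iodomethylidene)pent-4-enal F3. The kinetic lithium enolate of F1, formed at the ring CH2 with LiN(iPr)2 at −78 °C, adds to F3 anti to the aryl group, and the aldolate is silylated with tBuMe2SiOTf to (3R,4R,5R)-5-[(Z)-1-(tert-butyldimethylsilyloxy)-2-(iodomethylidene)pent-4-en-1-yl]-2-methoxy-3-methyl-4-(3,4,5-trimethoxyphenyl)cyclopentan-1-one F4. An intramolecular palladium-catalysed ketone α-alkenylation of F4 (Pd(PPh3)4, KOtBu, THF) then makes the C5–C4 bond and gives (1R,5R,6R,7R)-2-(tert-butyldimethylsilyloxy)-5-methoxy-6-methyl-3-(prop-2-en-1-yl)-7-(3,4,5-trimethoxyphenyl)bicyclo[3.2.1]oct-3-en-8-one F5. Bu4NF converts F5 into (1R,5R,6R,7R)-2-hydroxy-5-methoxy-6-methyl-3-(prop-2-en-1-yl)-7-(3,4,5-trimethoxyphenyl)bicyclo[3.2.1]oct-3-en-8-one F6, and Dess–Martin oxidation of F6 returns to 17.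

2. Step 11. The peracid may epoxidise the allyl double bond in competition with the Baeyer–Villiger reaction, and the acid by-product may open the acyl ketal. Fallback, setting out from 17 and coming back at 18: the terminal alkene is masked first as its vicinal dibromide with pyridinium tribromide (1 equiv, CH2Cl2, −78 °C, to outrun bromination of the electron-rich arene), giving (1R,5R,6R,7R)-3-(2,3-dibromopropyl)-5-methoxy-6-methyl-7-(3,4,5-trimethoxyphenyl)bicyclo[3.2.1]oct-3-ene-2,8-dione F7. Baeyer–Villiger oxidation of F7 with mCPBA then gives (1R,5S,8R,9R)-3-(2,3-dibromopropyl)-5-methoxy-9-methyl-8-(3,4,5-trimethoxyphenyl)-6-oxabicyclo[3.2.2]non-3-ene-2,7-dione F8. NaI in acetone (50 °C) removes both bromine atoms from F8 and regenerates the allyl group of 18; this neutral debromination is chosen over zinc, which could cleave the γ-acyloxy enone reductively.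

3. Step 2. Base-mediated double-bond migration in the γ-acidic glutaconate and competing protodeboronation may lower the enantiomeric purity set at C8. Fallback, setting out from 1 (together with 3) and coming back at 4: 1 is arylated with 3 under an achiral catalyst ([Rh(OH)(cod)]2, dioxane/H2O) to achiral dimethyl 3-(3,4,5-trimethoxyphenyl)pentanedioate F9. LiOH hydrolysis of F9 gives 3-(3,4,5-trimethoxyphenyl)pentanedioic acid F10, and Ac2O closes F10 to 4-(3,4,5-trimethoxyphenyl)oxane-2,6-dione F11. Desymmetrising methanolysis of F11 with MeOH and the modified cinchona alkaloid hydroquinidine anthraquinone-1,4-diyl diether, (DHQD)2AQN, or its hydroquinine pseudoenantiomer, whichever delivers the (3S) acid, gives (3S)-5-methoxy-5-oxo-3-(3,4,5-trimethoxyphenyl)pentanoic acid F12. Dianion methylation of F12 α to the ester (LiN(iPr)2, 2.2 equiv; MeI) gives (3S)-5-methoxy-4-methyl-5-oxo-3-(3,4,5-trimethoxyphenyl)pentanoic acid F13 as a mixture of C4 epimers, and esterification of F13 with Me3SiCHN2 returns to 4.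

Further compounds
F1 | step 9 | (2RS,3R,4S)-2-methoxy-3-methyl-4-(3,4,5-trimethoxyphenyl)cyclopentan-1-one | O=C1C(OC)[C@H](C)[C@@H](c2cc(OC)c(OC)c(OC)c2)C1
F2 | step 9 | (Z)-2-(iodomethylidene)pent-4-en-1-ol | OC/C(=C\I)CC=C
F3 | step 9 | (Z)-2-(iodomethylidene)pent-4-enal | O=C/C(=C\I)CC=C
F4 | step 9 | (3R,4R,5R)-5-[(Z)-1-(tert-butyldimethylsilyloxy)-2-(iodomethylidene)pent-4-en-1-yl]-2-methoxy-3-methyl-4-(3,4,5-trimethoxyphenyl)cyclopentan-1-one | O=C1C(OC)[C@H](C)[C@@H](c2cc(OC)c(OC)c(OC)c2)[C@@H]1C(O[Si](C)(C)C(C)(C)C)/C(=C\I)CC=C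
F5 | step 9 | (1R,5R,6R,7R)-2-(tert-butyldimethylsilyloxy)-5-methoxy-6-methyl-3-(prop-2-en-1-yl)-7-(3,4,5-trimethoxyphenyl)bicyclo[3.2.1]oct-3-en-8-one | C=CCC1=C[C@@]2(OC)C(=O)[C@@H](C1O[Si](C)(C)C(C)(C)C)[C@H](c1cc(OC)c(OC)c(OC)c1)[C@H]2C
F6 | step 9 | (1R,5R,6R,7R)-2-hydroxy-5-methoxy-6-methyl-3-(prop-2-en-1-yl)-7-(3,4,5-trimethoxyphenyl)bicyclo[3.2.1]oct-3-en-8-one | C=CCC1=C[C@@]2(OC)C(=O)[C@@H](C1O)[C@H](c1cc(OC)c(OC)c(OC)c1)[C@H]2C
F7 | step 11 | (1R,5R,6R,7R)-3-(2,3-dibromopropyl)-5-methoxy-6-methyl-7-(3,4,5-trimethoxyphenyl)bicyclo[3.2.1]oct-3-ene-2,8-dione | BrCC(Br)CC1=C[C@@]2(OC)C(=O)[C@@H](C1=O)[C@H](c1cc(OC)c(OC)c(OC)c1)[C@H]2C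
F8 | step 11 | (1R,5S,8R,9R)-3-(2,3-dibromopropyl)-5-methoxy-9-methyl-8-(3,4,5-trimethoxyphenyl)-6-oxabicyclo[3.2.2]non-3-ene-2,7-dione | BrCC(Br)CC1=C[C@@]2(OC)OC(=O)[C@@H](C1=O)[C@H](c1cc(OC)c(OC)c(OC)c1)[C@H]2C
F9 | step 2 | dimethyl 3-(3,4,5-trimethoxyphenyl)pentanedioate | COC(=O)CC(c1cc(OC)c(OC)c(OC)c1)CC(=O)OC
F10 | step 2 | 3-(3,4,5-trimethoxyphenyl)pentanedioic acid | OC(=O)CC(c1cc(OC)c(OC)c(OC)c1)CC(=O)O
F11 | step 2 | 4-(3,4,5-trimethoxyphenyl)oxane-2,6-dione | O=C1CC(c2cc(OC)c(OC)c(OC)c2)CC(=O)O1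
F12 | step 2 | (3S)-5-methoxy-5-oxo-3-(3,4,5-trimethoxyphenyl)pentanoic acid | OC(=O)C[C@H](c1cc(OC)c(OC)c(OC)c1)CC(=O)OC
F13 | step 2 | (3S)-5-methoxy-4-methyl-5-oxo-3-(3,4,5-trimethoxyphenyl)pentanoic acid (C4 epimers) | OC(=O)C[C@H](c1cc(OC)c(OC)c(OC)c1)C(C)C(=O)OC
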